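Assumption: the target (3,5-dihydroxy-2-(3,5-dihydroxy-4-methoxyphenyl)-7,8-dimethoxy-4H-chromen-4-one) has no stereocentre, so "single enantiomer" means the achiral compound itself and no stereocontrol is needed.

**Retrosynthetic overview**
1. Target ⇐ hydrogenolysis of two B-ring benzyl ethers, preceded by chelation-controlled cleavage of the 5-OMe of a 3-hydroxy-5,7,8-trimethoxyflavone.
2. 3-OH ⇐ epoxidation and ring-opening at C2=C3 of the flavone; the pyranone C-ring (the only ring formed) ⇐ oxidative cyclisation of a 2'-hydroxychalcone.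
3. Chalcone Cα–Cβ bond ⇐ Claisen–Schmidt aldol condensation of 2-hydroxy-3,4,6-trimethoxyacetophenone with 3,5-bis(benzyloxy)-4-methoxybenzaldehyde.
4. Acetophenone ⇐ 3,4,5-trimethoxyphenol (O-methylation, then Friedel–Crafts acetylation with ortho-demethylation). Aldehyde ⇐ methyl gallate (4-O-methylation, benzylation, reduction, oxidation).

**Route**

Step 1
Reactants: 1 methyl gallate (methyl 3,4,5-trihydroxybenzoate)
Product: 2 methyl 3,5-dihydroxy-4-methoxybenzoate
Conditions: MeI (1.05 equiv), KHCO3 (1.5 equiv), DMF, 25–30 °C, N2, 24–48 h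
Reagents that add atoms: iodomethane, CI
Why: Williamson O-alkylation; the 4-OH para to the ester is the most acidic, so the weak base ionises and methylates it selectively.

Step 2
Reactants: 2 methyl 3,5-dihydroxy-4-methoxybenzoate
Product: 3 methyl 3,5-bis(benzyloxy)-4-methoxybenzoate
Conditions: BnBr (2.4 equiv), K2CO3 (3 equiv), DMF, 60 °C
Reagents that add atoms: benzyl bromide, BrCc1ccccc1
Why: exhaustive Williamson benzylation of the two remaining phenols; benzyl ethers survive every later basic, oxidative and thermal step.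

Step 3
Reactants: 3 methyl 3,5-bis(benzyloxy)-4-methoxybenzoate
Product: 4 [3,5-bis(benzyloxy)-4-methoxyphenyl]methanol
Conditions: LiAlH4, THF, 0 °C to rt; Fieser work-up
Reagents that add atoms: none
Why: hydride reduction of the ester to the benzylic alcohol; aryl ethers are inert.

Step 4
Reactants: 4 [3,5-bis(benzyloxy)-4-methoxyphenyl]methanol
Product: 5 3,5-bis(benzyloxy)-4-methoxybenzaldehyde
Conditions: activated MnO2 (10 equiv), CH2Cl2, rt
Reagents that add atoms: none
Why: MnO2 oxidation of an electron-rich benzylic alcohol stops cleanly at the aldehyde.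

Step 5
Reactants: 6 3,4,5-trimethoxyphenol
Product: 7 1,2,3,5-tetramethoxybenzene
Conditions: MeI (1.5 equiv), K2CO3 (2 equiv), acetone, reflux
Reagents that add atoms: iodomethane, CI
Why: simple Williamson methylation of a single phenol gives the symmetric arene.

Step 6
Reactants: 7 1,2,3,5-tetramethoxybenzene
Product: 9 2-hydroxy-3,4,6-trimethoxyacetophenone, via 2,3,4,6-tetramethoxyacetophenone 8 (not isolated)
Conditions: AcCl (1.2 equiv), AlCl3 (2.5 equiv), Et2O, 0 °C to rt (brief reflux); aq. HCl work-up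
Reagents that add atoms: acetyl chloride, CC(Cl)=O
Why: Friedel–Crafts acylation can only occur at the two equivalent free positions; the Al-chelated ketone then loses the more crowded ortho-methoxy group (the one flanked by the acetyl and the 3-OMe), which is the classical outcome for this arene. Confirm by NOE (6-OMe to H-5) and the chelated OH signal.

Step 7
Reactants: 9 2-hydroxy-3,4,6-trimethoxyacetophenone; 5 3,5-bis(benzyloxy)-4-methoxybenzaldehyde
Product: 11 (E)-3-[3,5-bis(benzyloxy)-4-methoxyphenyl]-1-(2-hydroxy-3,4,6-trimethoxyphenyl)prop-2-en-1-one, via aldol adduct 10 (not isolated)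
Conditions: 50% aq. KOH (10 equiv), EtOH, rt, 48 h; then cold dil. HCl
Reagents that add atoms: none
Why: Claisen–Schmidt aldol condensation between the methyl ketone enolate and a non-enolisable aldehyde; E1cB dehydration gives the conjugated E-chalcone.

Step 8
Reactants: 11 the (E)-chalcone
Product: 13 2-[3,5-bis(benzyloxy)-4-methoxyphenyl]-5,7,8-trimethoxy-4H-chromen-4-one, via flavanone 12 (not isolated)
Conditions: I2 (10 mol%), DMSO, 130 °C, 2 h; aq. Na2S2O3 wash
Reagents that add atoms: none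
Why: iodine-catalysed oxidative cyclisation (oxa-Michael closure of the only free phenol, then dehydrogenation with DMSO as terminal oxidant); the single free OH fixes the 5,7,8-pattern.

Step 9
Reactants: 13 the 5,7,8-trimethoxyflavone
Product: 15 2-[3,5-bis(benzyloxy)-4-methoxyphenyl]-3-hydroxy-5,7,8-trimethoxy-4H-chromen-4-one, via flavone 2,3-epoxide 14 (not isolated)
Conditions: DMDO (about 0.07 M in acetone, 3–4 equiv), CH2Cl2, 0 °C to rt, 12–24 h; concentrate; then p-TsOH·H2O (10 mol%), CHCl3, rt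
Reagents that add atoms: dimethyldioxirane, CC1(C)OO1
Why: dioxirane epoxidation of the electron-rich enol-ether C2=C3 bond, then acid-catalysed epoxide opening and tautomerisation to the flavonol; this avoids the aurone problem of direct chalcone oxidation when a 6'-OMe is present.

Step 10
Reactants: 15 the 3-hydroxy-5,7,8-trimethoxyflavone
Product: 16 2-[3,5-bis(benzyloxy)-4-methoxyphenyl]-3,5-dihydroxy-7,8-dimethoxy-4H-chromen-4-one
Conditions: anhydrous AlCl3 (5 equiv), MeCN, 0 °C to rt, TLC control; then 2 M HCl, 40 °C, 15 min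
Reagents that add atoms: none
Why: chelation-controlled Lewis-acid demethylation; only the 5-OMe peri to the C4 carbonyl forms the six-membered Al chelate that is opened by chloride. MeCN moderates AlCl3 so the 7-, 8-, 4'-OMe and benzyl ethers are kept; any partly debenzylated material converges in step 11.

Step 11
Reactants: 16 the 5-hydroxy dibenzyl ether
Product: 17 3,5-dihydroxy-2-(3,5-dihydroxy-4-methoxyphenyl)-7,8-dimethoxy-4H-chromen-4-one (target)
Conditions: H2 (1 atm), 10% Pd/C, THF–MeOH 1:1, rt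
Reagents that add atoms: none
Why: catalytic hydrogenolysis of aryl benzyl ethers; methyl ethers and the flavonol C2=C3 bond are untouched under these mild conditions.

**Compound list**
1 | methyl gallate (methyl 3,4,5-trihydroxybenzoate) | COC(=O)c1cc(O)c(O)c(O)c1 | starting material
2 | methyl 3,5-dihydroxy-4-methoxybenzoate | COC(=O)c1cc(O)c(OC)c(O)c1 | intermediate
3 | methyl 3,5-bis(benzyloxy)-4-methoxybenzoate | COC(=O)c1cc(OCc2ccccc2)c(OC)c(OCc2ccccc2)c1 | intermediate
4 | [3,5-bis(benzyloxy)-4-methoxyphenyl]methanol | OCc1cc(OCc2ccccc2)c(OC)c(OCc2ccccc2)c1 | intermediate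
5 | 3,5-bis(benzyloxy)-4-methoxybenzaldehyde | O=Cc1cc(OCc2ccccc2)c(OC)c(OCc2ccccc2)c1 | intermediate
6 | 3,4,5-trimethoxyphenol | COc1cc(O)cc(OC)c1OC | starting material
7 | 1,2,3,5-tetramethoxybenzene | COc1cc(OC)c(OC)c(OC)c1 | intermediate
8 | 2,3,4,6-tetramethoxyacetophenone | CC(=O)c1c(OC)cc(OC)c(OC)c1OC | intermediate (not isolated)
9 | 2-hydroxy-3,4,6-trimethoxyacetophenone | CC(=O)c1c(OC)cc(OC)c(OC)c1O | intermediate
10 | 3-[3,5-bis(benzyloxy)-4-methoxyphenyl]-3-hydroxy-1-(2-hydroxy-3,4,6-trimethoxyphenyl)propan-1-one (racemic aldol adduct) | COc1cc(OC)c(C(=O)CC(O)c2cc(OCc3ccccc3)c(OC)c(OCc3ccccc3)c2)c(O)c1OC | intermediate (not isolated)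
11 | (E)-3-[3,5-bis(benzyloxy)-4-methoxyphenyl]-1-(2-hydroxy-3,4,6-trimethoxyphenyl)prop-2-en-1-one | COc1cc(OC)c(C(=O)/C=C/c2cc(OCc3ccccc3)c(OC)c(OCc3ccccc3)c2)c(O)c1OC | intermediate
12 | 2-[3,5-bis(benzyloxy)-4-methoxyphenyl]-5,7,8-trimethoxychroman-4-one (racemic flavanone) | COc1cc(OC)c2C(=O)CC(c3cc(OCc4ccccc4)c(OC)c(OCc4ccccc4)c3)Oc2c1OC | intermediate (not isolated)
13 | 2-[3,5-bis(benzyloxy)-4-methoxyphenyl]-5,7,8-trimethoxy-4H-chromen-4-one | COc1cc(OC)c2c(=O)cc(-c3cc(OCc4ccccc4)c(OC)c(OCc4ccccc4)c3)oc2c1OC | intermediate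
14 | 2,3-epoxy-2-[3,5-bis(benzyloxy)-4-methoxyphenyl]-5,7,8-trimethoxychroman-4-one (racemic) | COc1cc(OC)c2C(=O)C3OC3(c4cc(OCc5ccccc5)c(OC)c(OCc5ccccc5)c4)Oc2c1OC | intermediate (not isolated)
15 | 2-[3,5-bis(benzyloxy)-4-methoxyphenyl]-3-hydroxy-5,7,8-trimethoxy-4H-chromen-4-one | COc1cc(OC)c2c(=O)c(O)c(-c3cc(OCc4ccccc4)c(OC)c(OCc4ccccc4)c3)oc2c1OC | intermediate
16 | 2-[3,5-bis(benzyloxy)-4-methoxyphenyl]-3,5-dihydroxy-7,8-dimethoxy-4H-chromen-4-one | COc1cc(O)c2c(=O)c(O)c(-c3cc(OCc4ccccc4)c(OC)c(OCc4ccccc4)c3)oc2c1OC | intermediate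
17 | 3,5-dihydroxy-2-(3,5-dihydroxy-4-methoxyphenyl)-7,8-dimethoxy-4H-chromen-4-one | COc1cc(O)c2c(=O)c(O)c(-c3cc(O)c(OC)c(O)c3)oc2c1OC | target

**Totals**
Total step count: 11. Longest linear sequence: 9 steps (steps 1–4, then 7–11).

**Three steps most likely to fail, with fallbacks**

Step 9 (C3 hydroxylation with DMDO; slow epoxidation, possible attack on benzylic C–H or the electron-rich A-ring). The fallback sets out from 13 and comes back at 15. Flavone 13 is deprotonated at C3 with LDA in THF at −78 °C to give 2-[3,5-bis(benzyloxy)-4-methoxyphenyl]-3-lithio-5,7,8-trimethoxy-4H-chromen-4-one F3. This is quenched with B(OMe)3 to give dimethyl {2-[3,5-bis(benzyloxy)-4-methoxyphenyl]-5,7,8-trimethoxy-4-oxo-4H-chromen-3-yl}boronate F4. Without isolation, F4 is oxidised with H2O2/AcOH to flavonol 15. This replaces electrophilic epoxidation by a metalation, borylation and oxidation sequence.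

Step 10 (selective 5-O-demethylation; risk of cleaving the 8-OMe or 4'-OMe, or messy partial debenzylation). The fallback sets out from 15 and comes back at 17, bypassing 16. Hydrogenolysis of 15 (H2, Pd/C) gives 2-(3,5-dihydroxy-4-methoxyphenyl)-3-hydroxy-5,7,8-trimethoxy-4H-chromen-4-one F5. Ac2O/pyridine/DMAP converts it to 5-(3-acetoxy-5,7,8-trimethoxy-4-oxo-4H-chromen-2-yl)-2-methoxy-1,3-phenylene diacetate F6. BCl3 in CH2Cl2 (−78 to 0 °C) then removes only the carbonyl-chelated 5-OMe, the acetates deactivating and shielding everything else, to give 5-(3-acetoxy-5-hydroxy-7,8-dimethoxy-4-oxo-4H-chromen-2-yl)-2-methoxy-1,3-phenylene diacetate F7. Methanolysis (1 M HCl in MeOH, 40 °C) delivers 17.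

Step 1 (mono-methylation of methyl gallate; over- or mis-alkylation). The fallback sets out from 1 and comes back at 2. Compound 1 is peracetylated (Ac2O, pyridine) to methyl 3,4,5-triacetoxybenzoate F1. MeI/K2CO3 in refluxing acetone cleaves only the most labile para-acetate and methylates the phenoxide in situ, giving methyl 3,5-diacetoxy-4-methoxybenzoate F2. Methanolysis (HCl, MeOH) returns 2.

**Further compounds**
F1 | step 1 | methyl 3,4,5-triacetoxybenzoate | COC(=O)c1cc(OC(C)=O)c(OC(C)=O)c(OC(C)=O)c1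
F2 | step 1 | methyl 3,5-diacetoxy-4-methoxybenzoate | COC(=O)c1cc(OC(C)=O)c(OC)c(OC(C)=O)c1
F3 | step 9 | 2-[3,5-bis(benzyloxy)-4-methoxyphenyl]-3-lithio-5,7,8-trimethoxy-4H-chromen-4-one | [Li]c1c(-c2cc(OCc3ccccc3)c(OC)c(OCc3ccccc3)c2)oc2c(OC)c(OC)cc(OC)c2c1=O
F4 | step 9 | dimethyl {2-[3,5-bis(benzyloxy)-4-methoxyphenyl]-5,7,8-trimethoxy-4-oxo-4H-chromen-3-yl}boronate | COB(OC)c1c(-c2cc(OCc3ccccc3)c(OC)c(OCc3ccccc3)c2)oc2c(OC)c(OC)cc(OC)c2c1=O
F5 | step 10 | 2-(3,5-dihydroxy-4-methoxyphenyl)-3-hydroxy-5,7,8-trimethoxy-4H-chromen-4-one | COc1cc(OC)c2c(=O)c(O)c(-c3cc(O)c(OC)c(O)c3)oc2c1OC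
F6 | step 10 | 5-(3-acetoxy-5,7,8-trimethoxy-4-oxo-4H-chromen-2-yl)-2-methoxy-1,3-phenylene diacetate | COc1cc(OC)c2c(=O)c(OC(C)=O)c(-c3cc(OC(C)=O)c(OC)c(OC(C)=O)c3)oc2c1OC
F7 | step 10 | 5-(3-acetoxy-5-hydroxy-7,8-dimethoxy-4-oxo-4H-chromen-2-yl)-2-methoxy-1,3-phenylene diacetate | COc1cc(O)c2c(=O)c(OC(C)=O)c(-c3cc(OC(C)=O)c(OC)c(OC(C)=O)c3)oc2c1OC
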